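**Plan**

- Retrosynthetic cuts: the benzyl groups; then the ester C(=O)–O bond between the Cα carboxyl and the second danshensu unit, redrawn as the O3–C(=O) bond of an aryl lactone; then the Cα–C(=O) and O3–C(=O) bonds, both to carbon monoxide, which leaves a 2-alkynylphenol; finally the ring A C2–C(sp) bond (Sonogashira) and the propenoate C=C on C1 (Horner–Wadsworth–Emmons with a danshensu phosphonoacetate).
- Enabling feature: the carboxyl carbon, Cα, C2 and C3 of the central ring A and the oxygen on C3 form a five-atom chain, so one CO can bridge O3 and Cα as a five-membered benzofuran-2(3H)-one. Being a phenolic ester, this lactone is also the acyl donor for the hindered ester.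
- Forward order: the ring A bromoaldehyde is joined to ring B through the alkyne, then to the danshensu-bearing propenoate arm, and O3 is freed. Cyclocarbonylation closes the only ring made in the route, the alkoxide of the second danshensu unit opens it again, and debenzylation finishes.
- Stereochemistry: both stereocentres are the (R)-carbinol carbons of commercial danshensu and react only at oxygen. The disubstituted alkene is E from the olefination; the trisubstituted alkene (rings A and B cis) is E from syn H–Pd addition.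

Key step: step 10

Remark: ring A is the central catechol ring, numbered C1 (propenoate arm), C2 (bearing Cα), C3 and C4 (oxygens); Cα and Cβ are the trisubstituted-alkene carbons bonded to ring A and ring B; danshensu is used as its commercial sodium salt.

**Route**

Step 1
Reactants: 1 danshensu sodium salt
Product: 2 benzyl (R)-3-[3,4-bis(benzyloxy)phenyl]-2-hydroxypropanoate
Conditions: BnBr (3.3 equiv), K2CO3, DMF, rt, under argon
Reagents that add atoms: benzyl bromide, BrCc1ccccc1
Why: Williamson O-alkylation of the two phenoxides and the carboxylate under carbonate base should leave the far less acidic secondary hydroxyl free and the stereocentre untouched.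

Step 2
Reactants: 2 benzyl (R)-3-[3,4-bis(benzyloxy)phenyl]-2-hydroxypropanoate; 3 diethylphosphonoacetic acid
Product: 4 benzyl (R)-3-[3,4-bis(benzyloxy)phenyl]-2-{[2-(diethoxyphosphoryl)acetyl]oxy}propanoate
Conditions: DCC, DMAP (cat.), CH2Cl2, 0 °C to rt
Reagents that add atoms: none
Why: Steglich esterification acylates the secondary alcohol on oxygen with retention and delivers the Horner–Wadsworth–Emmons reagent for the caffeoyl arm.

Step 3
Reactants: 5 2-bromoisovanillin (2-bromo-3-hydroxy-4-methoxybenzaldehyde)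
Product: 6 2-bromo-3,4-dihydroxybenzaldehyde
Conditions: BBr3, CH2Cl2, −78 °C to rt; aqueous work-up
Reagents that add atoms: none
Why: Lewis-acid cleavage of the aryl methyl ether by BBr3 proceeds through the aryloxyborane and bromomethane, with the aldehyde and aryl bromide inert.

Step 4
Reactants: 6 2-bromo-3,4-dihydroxybenzaldehyde
Product: 7 4-(benzyloxy)-2-bromo-3-hydroxybenzaldehyde
Conditions: BnBr (1.0 equiv), NaHCO3, NaI (cat.), DMF, 40 °C
Reagents that add atoms: benzyl bromide, BrCc1ccccc1
Why: Regioselective Williamson etherification: the 4-OH para to the formyl group is the more acidic and less hindered hydroxyl, so a weak base should alkylate it preferentially, as in the 4-O-benzylation of protocatechualdehyde.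

Step 5
Reactants: 7 4-(benzyloxy)-2-bromo-3-hydroxybenzaldehyde
Product: 8 4-(benzyloxy)-2-bromo-3-[(tert-butyldimethylsilyl)oxy]benzaldehyde
Conditions: TBSCl, imidazole, DMF, rt
Reagents that add atoms: tert-butyldimethylsilyl chloride, CC(C)(C)[Si](C)(C)Cl
Why: Silylation of the remaining phenol masks O3 so that no ortho-alkynyl phenoxide can cyclise to a benzofuran during the cross-coupling and olefination steps.

Step 6
Reactants: 9 3,4-bis(benzyloxy)benzaldehyde
Product: 10 1,2-bis(benzyloxy)-4-ethynylbenzene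
Conditions: dimethyl (1-diazo-2-oxopropyl)phosphonate, K2CO3, MeOH/THF, rt
Reagents that add atoms: dimethyl (1-diazo-2-oxopropyl)phosphonate (Ohira–Bestmann reagent), COP(=O)(OC)C(=[N+]=[N-])C(C)=O
Why: Seyferth–Gilbert homologation with the Ohira–Bestmann reagent turns the non-enolisable aryl aldehyde into the terminal alkyne under mild carbonate/methanol conditions.

Step 7
Reactants: 8 4-(benzyloxy)-2-bromo-3-[(tert-butyldimethylsilyl)oxy]benzaldehyde; 10 1,2-bis(benzyloxy)-4-ethynylbenzene
Product: 11 4-(benzyloxy)-2-{[3,4-bis(benzyloxy)phenyl]ethynyl}-3-[(tert-butyldimethylsilyl)oxy]benzaldehyde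
Conditions: PdCl2(PPh3)2 (5 mol %), CuI (5 mol %), Et3N, THF, 60 °C, degassed
Reagents that add atoms: none
Why: Sonogashira coupling; the ortho formyl group accelerates oxidative addition into the hindered C2–Br bond, and the silyl ether prevents Pd/Cu-mediated closure to the benzofuran.

Step 8
Reactants: 11 the 2-alkynylbenzaldehyde; 4 the danshensu phosphonoacetate
Product: 12 benzyl (R)-2-{[(E)-3-(4-(benzyloxy)-2-{[3,4-bis(benzyloxy)phenyl]ethynyl}-3-[(tert-butyldimethylsilyl)oxy]phenyl)prop-2-enoyl]oxy}-3-[3,4-bis(benzyloxy)phenyl]propanoate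
Conditions: LiCl, iPr2NEt, MeCN/THF, rt
Reagents that add atoms: none
Why: Horner–Wadsworth–Emmons olefination under Masamune–Roush conditions should give the E-cinnamate without epimerising the α-acyloxy ester stereocentre or cleaving the aryl silyl ether.

Step 9
Reactants: 12 the silyl-protected alkynyl cinnamate
Product: 13 benzyl (R)-2-{[(E)-3-(4-(benzyloxy)-2-{[3,4-bis(benzyloxy)phenyl]ethynyl}-3-hydroxyphenyl)prop-2-enoyl]oxy}-3-[3,4-bis(benzyloxy)phenyl]propanoate
Conditions: TBAF, AcOH, THF, 0 °C
Reagents that add atoms: none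
Why: Fluoride desilylation buffered with acetic acid frees O3 as the neutral phenol, so base-induced 5-endo cyclisation onto the alkyne and ester cleavage should be avoided.

Step 10
Reactants: 13 the 2-alkynylphenol
Product: 14 benzyl (R)-2-{[(E)-3-{(3E)-7-(benzyloxy)-3-[3,4-bis(benzyloxy)benzylidene]-2-oxo-2,3-dihydro-1-benzofuran-4-yl}prop-2-enoyl]oxy}-3-[3,4-bis(benzyloxy)phenyl]propanoate
Conditions: Pd2(dba)3·CHCl3 (2.5 mol %), dppb (6 mol %), TsOH·H2O (5 mol %), CO (20 bar), toluene, 70 °C, dark
Reagents that add atoms: carbon monoxide, [C-]#[O+]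
Why: Pd(0)/dppb and the acid give a palladium hydride (equivalently, O3–H adds oxidatively to Pd(0)), which adds syn across the alkyne with Pd on Cα; CO then inserts into the vinyl–Pd bond and O3 attacks the acyl-palladium, releasing the lactone and regenerating Pd–H. The closest known reaction type is the palladium-catalysed cyclocarbonylation (hydrocarbonylative lactonisation) of alkynols and 2-alkynylphenols to α-alkylidene lactones, together with the syn hydroaryloxycarbonylation of alkynes with phenols. The single ring closes by 5-exo-trig acyl substitution of O3 at the acyl-palladium carbon, after migratory insertion has made the Cα–C(=O) bond. No stereocentre arises; the E geometry (H on Cβ cis to the carbonyl, ring B cis to ring A) is fixed by the syn addition of H and Pd and should be kept by moderate temperature, exclusion of light and short reaction time. The step needs regioselective hydropalladation and chemoselectivity against 5-endo-dig oxypalladation to the 2-arylbenzofuran and against insertion of the acyl-palladium into the cinnamate alkene: only an acyl group on Cα is within reach of O3 (an acyl on Cβ would sit trans to ring A and cannot lactonise), and the Pd(0) source, the absence of base and oxidant and the CO pressure keep the phenol protonated and disfavour Pd(II)-type cycloisomerisation.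

Step 11
Reactants: 14 the (E)-arylidene benzofuranone; 2 benzyl (R)-3-[3,4-bis(benzyloxy)phenyl]-2-hydroxypropanoate
Product: 17 nona-O-benzyl salvianolic acid E, via lithium alkoxide 15 (not isolated), via lithium phenoxide 16 (not isolated)
Conditions: 2 (1.2 equiv), LiHMDS (1.1 equiv), THF, −78 °C; then 14, −78 to −30 °C; AcOH quench
Reagents that add atoms: none
Why: Acyl transfer from a phenolic lactone acting as a built-in active ester: the lithium alkoxide adds to the lactone carbonyl and the tetrahedral intermediate collapses to the hindered ester with release of the much less basic O3 phenoxide (the logic of alkoxide opening of aryl esters and β-lactams); the carbinol configuration is retained because only its O–H bond reacts, and the alkene is not touched.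

Step 12
Reactants: 17 nona-O-benzyl salvianolic acid E
Product: 18 salvianolic acid E
Conditions: BCl3 (excess), pentamethylbenzene, CH2Cl2, −78 to −40 °C; MeOH/H2O quench; reversed-phase purification
Reagents that add atoms: none
Why: Lewis-acid debenzylation with BCl3 and pentamethylbenzene as a non-basic benzyl-cation scavenger should cleave the seven aryl benzyl ethers and two benzyl esters at low temperature without any reduction, so both alkenes, both secondary esters and both stereocentres remain.

**Compound list**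

1 | danshensu sodium salt, sodium (R)-3-(3,4-dihydroxyphenyl)-2-hydroxypropanoate | O[C@H](Cc1ccc(O)c(O)c1)C(=O)[O-].[Na+] | starting material
2 | benzyl (R)-3-[3,4-bis(benzyloxy)phenyl]-2-hydroxypropanoate | O[C@H](Cc1ccc(OCc2ccccc2)c(OCc2ccccc2)c1)C(=O)OCc1ccccc1 | intermediate
3 | diethylphosphonoacetic acid | CCOP(=O)(OCC)CC(=O)O | starting material
4 | benzyl (R)-3-[3,4-bis(benzyloxy)phenyl]-2-{[2-(diethoxyphosphoryl)acetyl]oxy}propanoate | CCOP(=O)(OCC)CC(=O)O[C@H](Cc1ccc(OCc2ccccc2)c(OCc2ccccc2)c1)C(=O)OCc1ccccc1 | intermediate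
5 | 2-bromoisovanillin (2-bromo-3-hydroxy-4-methoxybenzaldehyde) | COc1ccc(C=O)c(Br)c1O | starting material
6 | 2-bromo-3,4-dihydroxybenzaldehyde | O=Cc1ccc(O)c(O)c1Br | intermediate
7 | 4-(benzyloxy)-2-bromo-3-hydroxybenzaldehyde | O=Cc1ccc(OCc2ccccc2)c(O)c1Br | intermediate
8 | 4-(benzyloxy)-2-bromo-3-[(tert-butyldimethylsilyl)oxy]benzaldehyde | O=Cc1ccc(OCc2ccccc2)c(O[Si](C)(C)C(C)(C)C)c1Br | intermediate
9 | 3,4-bis(benzyloxy)benzaldehyde | O=Cc1ccc(OCc2ccccc2)c(OCc2ccccc2)c1 | starting material
10 | 1,2-bis(benzyloxy)-4-ethynylbenzene | C#Cc1ccc(OCc2ccccc2)c(OCc2ccccc2)c1 | intermediate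
11 | 4-(benzyloxy)-2-{[3,4-bis(benzyloxy)phenyl]ethynyl}-3-[(tert-butyldimethylsilyl)oxy]benzaldehyde | O=Cc1ccc(OCc2ccccc2)c(O[Si](C)(C)C(C)(C)C)c1C#Cc1ccc(OCc2ccccc2)c(OCc2ccccc2)c1 | intermediate
12 | O3-TBS 2-alkynyl (E)-cinnamate of tribenzyl danshensu | O=C(/C=C/c1ccc(OCc2ccccc2)c(O[Si](C)(C)C(C)(C)C)c1C#Cc1ccc(OCc2ccccc2)c(OCc2ccccc2)c1)O[C@H](Cc1ccc(OCc2ccccc2)c(OCc2ccccc2)c1)C(=O)OCc1ccccc1 | intermediate
13 | 2-alkynylphenol (O3–H) carrying the protected danshensu (E)-cinnamate arm | O=C(/C=C/c1ccc(OCc2ccccc2)c(O)c1C#Cc1ccc(OCc2ccccc2)c(OCc2ccccc2)c1)O[C@H](Cc1ccc(OCc2ccccc2)c(OCc2ccccc2)c1)C(=O)OCc1ccccc1 | intermediate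
14 | (E)-3-[3,4-bis(benzyloxy)benzylidene]-7-(benzyloxy)benzofuran-2(3H)-one carrying the protected danshensu (E)-propenoate arm at C4 | O=C(/C=C/c1ccc(OCc2ccccc2)c2OC(=O)/C(=C/c3ccc(OCc4ccccc4)c(OCc4ccccc4)c3)c12)O[C@H](Cc1ccc(OCc2ccccc2)c(OCc2ccccc2)c1)C(=O)OCc1ccccc1 | intermediate
15 | lithium alkoxide of 2 | [Li+].[O-][C@H](Cc1ccc(OCc2ccccc2)c(OCc2ccccc2)c1)C(=O)OCc1ccccc1 | intermediate
16 | lithium O3-phenoxide of 17 | O=C(/C=C/c1ccc(OCc2ccccc2)c([O-])c1/C(=C\c1ccc(OCc2ccccc2)c(OCc2ccccc2)c1)C(=O)O[C@H](Cc1ccc(OCc2ccccc2)c(OCc2ccccc2)c1)C(=O)OCc1ccccc1)O[C@H](Cc1ccc(OCc2ccccc2)c(OCc2ccccc2)c1)C(=O)OCc1ccccc1.[Li+] | intermediate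
17 | nona-O-benzyl salvianolic acid E (ring A 4-OBn and free 3-OH; ring B and both danshensu catechols as benzyl ethers; both carboxyls as benzyl esters; both alkenes E; both carbinol carbons R) | O=C(/C=C/c1ccc(OCc2ccccc2)c(O)c1/C(=C\c1ccc(OCc2ccccc2)c(OCc2ccccc2)c1)C(=O)O[C@H](Cc1ccc(OCc2ccccc2)c(OCc2ccccc2)c1)C(=O)OCc1ccccc1)O[C@H](Cc1ccc(OCc2ccccc2)c(OCc2ccccc2)c1)C(=O)OCc1ccccc1 | intermediate
18 | salvianolic acid E | O=C(/C=C/c1ccc(O)c(O)c1/C(=C\c1ccc(O)c(O)c1)C(=O)O[C@H](Cc1ccc(O)c(O)c1)C(=O)O)O[C@H](Cc1ccc(O)c(O)c1)C(=O)O | target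

**Step count and risks**

Total steps: 12. Longest linear sequence: 9 steps (5 to 18 through steps 3, 4, 5, 7, 8, 9, 10, 11, 12).

Steps most likely to fail:

1. Step 10. The alkynylphenol may cycloisomerise 5-endo-dig to the 2-arylbenzofuran, hydropalladation may take the opposite regiochemistry, the acyl-palladium may insert into the cinnamate alkene, or the kinetically set E geometry of the crowded arylidene lactone may be lost by reversible Pd–H addition. The fallback sets out from 12 and builds the same bonds stepwise with stoichiometric control. Palladium-catalysed syn hydrostannation (Bu3SnH, PdCl2(PPh3)2, THF, rt) should place tin on Cα, directed by the ortho-substituted ring A, giving the (E)-vinylstannane F1. Iododestannylation (I2, CH2Cl2, 0 °C) with retention gives the (E)-vinyl iodide F2. Buffered desilylation as in step 9 gives the iodo phenol F3. Carbonylative lactonisation of the vinyl iodide (Pd(PPh3)4, CO 1 atm, Et3N, MeCN, 50 °C), with retention at the vinyl carbon, comes back to the route at 14.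

2. Step 11. The alkoxide may add reversibly in oxa-Michael fashion to the arylidene lactone and scramble the alkene geometry, acyl attack by the hindered alkoxide may be slow, the α-acyloxy ester may epimerise, or the lactone may re-close on work-up. The fallback sets out from 14 and replaces acyl transfer from the lactone by a carboxylic acid coupling. Selective saponification of the aryl lactone (LiOH 1 equiv, THF/H2O, 0 °C) gives the hydroxy acid F4. Double silylation (TBSCl, imidazole, DMF) gives the silyl ether silyl ester F5, whose silyl ester is hydrolysed (AcOH, THF/H2O) to the O3-silylated acid F6. Yamaguchi esterification with 2 (2,4,6-trichlorobenzoyl chloride, Et3N, then DMAP, toluene) gives the O3-silylated diester F7. Buffered desilylation (TBAF, AcOH, THF, 0 °C) comes back to the route at 17.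

3. Step 12. Cleavage of the two benzyl esters may be incomplete, the benzyl cations may C-benzylate the catechol rings, or the Lewis acid may drive O3 back onto the neighbouring ester with loss of the danshensu unit. The fallback sets out from 17 and stages the deprotection by two different mechanisms. Silane-mediated palladium debenzylation (Pd(OAc)2, Et3SiH, Et3N, CH2Cl2, rt; then aqueous work-up) should remove only the two benzyl esters while sparing aryl benzyl ethers and alkenes, giving the heptabenzyl ether diacid F8. BCl3 with pentamethylbenzene at −78 °C then has only aryl benzyl ethers to cleave and comes back to the route at 18.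

**Further compounds**

F1 | step 10 | (E)-α-tributylstannyl stilbene (Sn on Cα, O3-TBS) with the protected danshensu cinnamate arm | O=C(/C=C/c1ccc(OCc2ccccc2)c(O[Si](C)(C)C(C)(C)C)c1/C(=C\c1ccc(OCc2ccccc2)c(OCc2ccccc2)c1)[Sn](CCCC)(CCCC)CCCC)O[C@H](Cc1ccc(OCc2ccccc2)c(OCc2ccccc2)c1)C(=O)OCc1ccccc1
F2 | step 10 | (E)-α-iodo stilbene (I on Cα, O3-TBS) with the protected danshensu cinnamate arm | O=C(/C=C/c1ccc(OCc2ccccc2)c(O[Si](C)(C)C(C)(C)C)c1/C(=C\c1ccc(OCc2ccccc2)c(OCc2ccccc2)c1)I)O[C@H](Cc1ccc(OCc2ccccc2)c(OCc2ccccc2)c1)C(=O)OCc1ccccc1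
F3 | step 10 | (E)-α-iodo stilbene with free O3 phenol and the protected danshensu cinnamate arm | O=C(/C=C/c1ccc(OCc2ccccc2)c(O)c1/C(=C\c1ccc(OCc2ccccc2)c(OCc2ccccc2)c1)I)O[C@H](Cc1ccc(OCc2ccccc2)c(OCc2ccccc2)c1)C(=O)OCc1ccccc1
F4 | step 11 | ring-opened hydroxy acid, (E)-2-aryl-3-[3,4-bis(benzyloxy)phenyl]acrylic acid with free O3 phenol | O=C(/C=C/c1ccc(OCc2ccccc2)c(O)c1/C(=C\c1ccc(OCc2ccccc2)c(OCc2ccccc2)c1)C(=O)O)O[C@H](Cc1ccc(OCc2ccccc2)c(OCc2ccccc2)c1)C(=O)OCc1ccccc1
F5 | step 11 | O3-TBS ether TBS ester of F4 | O=C(/C=C/c1ccc(OCc2ccccc2)c(O[Si](C)(C)C(C)(C)C)c1/C(=C\c1ccc(OCc2ccccc2)c(OCc2ccccc2)c1)C(=O)O[Si](C)(C)C(C)(C)C)O[C@H](Cc1ccc(OCc2ccccc2)c(OCc2ccccc2)c1)C(=O)OCc1ccccc1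
F6 | step 11 | O3-TBS ether of the (E)-2,3-diarylacrylic acid | O=C(/C=C/c1ccc(OCc2ccccc2)c(O[Si](C)(C)C(C)(C)C)c1/C(=C\c1ccc(OCc2ccccc2)c(OCc2ccccc2)c1)C(=O)O)O[C@H](Cc1ccc(OCc2ccccc2)c(OCc2ccccc2)c1)C(=O)OCc1ccccc1
F7 | step 11 | O3-TBS ether of nona-O-benzyl salvianolic acid E | O=C(/C=C/c1ccc(OCc2ccccc2)c(O[Si](C)(C)C(C)(C)C)c1/C(=C\c1ccc(OCc2ccccc2)c(OCc2ccccc2)c1)C(=O)O[C@H](Cc1ccc(OCc2ccccc2)c(OCc2ccccc2)c1)C(=O)OCc1ccccc1)O[C@H](Cc1ccc(OCc2ccccc2)c(OCc2ccccc2)c1)C(=O)OCc1ccccc1
F8 | step 12 | hepta-O-benzyl salvianolic acid E (both carboxylic acids free) | O=C(/C=C/c1ccc(OCc2ccccc2)c(O)c1/C(=C\c1ccc(OCc2ccccc2)c(OCc2ccccc2)c1)C(=O)O[C@H](Cc1ccc(OCc2ccccc2)c(OCc2ccccc2)c1)C(=O)O)O[C@H](Cc1ccc(OCc2ccccc2)c(OCc2ccccc2)c1)C(=O)O
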